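How much of the substrate has reacted in the flask after 2.5 d, how much target and intermediate B stand there, and is it still moving?

| flask | substrate | remark | time |
|---|---|---|---|
| spring | 0.060 M | run made earlier |  |
| autumn | 0.090 M | run made earlier |  |
| flask | 0.12 M |  | 2.5 d |

| run | time / h | substrate / % | target / % | intermediate B / % |
|---|---|---|---|---|
| spring | 4.00 | 7.7 | 2.3 | 77.6 |
| spring | 8.00 | 6.0 | 2.4 | 68.9 |
| spring | 20.0 | 5.8 | 3.7 | 55.3 |
| spring | 50.0 | 3.7 | 4.3 | 47.0 |
| autumn | 6.00 | 7.5 | 2.5 | 72.6 |
| autumn | 15.0 | 5.8 | 4.4 | 59.0 |
| autumn | 30.0 | 4.8 | 5.0 | 50.9 |
| autumn | 50.0 | 5.2 | 5.1 | 47.3 |

(standard deviation of a reading: 0.5 percentage points)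

1. at 2.5 d, what has stopped the reaction, if anything has (forward and back rates have come level / all of the substrate has reacted / it is still moving)
2. how much of the substrate has reacted by 2.5 d
3. how much target there is at 2.5 d, in percent of the substrate charged
4. how much intermediate B there is at 2.5 d, in percent of the substrate charged

- on the list of suspects stand: substrate -> target; substrate <-> intermediate A; intermediate A <-> intermediate B; intermediate B -> target; intermediate B <-> substrate; target -> over-reaction product
- what has gone from substrate into another species counts as reacted, even if it can come back
- the reaction counts as stopped when no species that holds the substrate changes by six tenths of a point or more over the second half of the time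

We build the flask one process at a time. First take the step between substrate and intermediate B by itself. Its mark is the lock, the substrate readings of both runs summed over the intermediate B readings summed, 0.0972, a pre-equilibrium as read. With this step by itself, 91.1% of the charge would sit as intermediate B, and that is the share reacted.

Now add the drain out of intermediate B. In the spring run intermediate B falls from 77.6% to 47.0%, and the ratio of substrate to intermediate B reads 0.0992 at the first reading and 0.0787 at the last; in the autumn run it reads 0.103 and 0.110, so the two runs show no common drift. This is the crossing: from the first readings on, we read substrate as falling along with intermediate B, at a ratio near the lock.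

The last readings of intermediate B, 47.0% and 47.3%, nearly match although the charges differ, so we carry them to the flask at 0.12 M, though that flask is read later than these runs. Their mean times the lock gives 4.58% substrate, so our own figure is 95.4% reacted.

Add the rest: target reads 4.3% and 5.1% at 50.0 h, and it counts as reacted already. The autumn run still loses 3.6 percentage points of intermediate B between 30.0 h and 50.0 h, so we call the flask still moving.

The forecast says it is still moving, with 95.5% reacted, close to our figure, target 5.2% and intermediate B 46%, fitted to “a plateau near 45%”.

The flask gives: it is still moving, with 95.6% reacted, target 4.15% and intermediate B 45.7%.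

    substrate → target (k = 4.80 × 10⁻⁴ /min)
    substrate ⇌ intermediate A (K = 7.40, k = 4.90 × 10⁻⁴ /min)
    intermediate A ⇌ intermediate B (K = 1.40, k = 9.20 × 10⁻⁴ /min)
    intermediate B → target (k = 2.90 × 10⁻⁵ /min)
    intermediate B ⇌ substrate (k = 0.00290 /min)
    target → over-reaction product (k = 8.60 × 10⁻⁴ /min)

The relaxation half-life between intermediate B and substrate, by that step alone, is 0.351 h, short against 2.5 d. The lock on this flask's intermediate B gives 4.44% substrate, and 4.4% stands there. A later reading is what breaks the forecast's plateau: in the flask left until 6.0 d, intermediate B stands at 37.2%, below it, and the lock on that gives 3.62% substrate against 3.54% found.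

The readings stem from a simulated flask on assumed constants; the scatter is artificial.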